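**Strategy.** The target, (S)-13-hydroxy-1-(2,4,6-trihydroxyphenyl)hexadecan-1-one, is disconnected at C6–C7 (chain numbered from the carbonyl carbon C1 on the phloroglucinol ring). The key step exploits the unbranched, heteroatom-free methylene run C2–C12 that separates the C1 ketone from the C13 carbinol: C6 and C7 carry no function, so a B-alkyl sp3–sp3 Suzuki coupling, which leaves no trace, fits best. In one pot, 9-BBN hydroboration reverses the polarity of the terminal alkene carbon of (S)-dec-9-en-4-ol (its hydroxyl is masked in situ as a borinate) and Pd/PCy3 joins it to the primary bromide of 6-bromohexanoylphloroglucinol tribenzyl ether, giving the whole C22 skeleton at its final oxidation level; hydrogenolysis then finishes.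

Key step: step 3

Remark on the chemistry: the single stereocentre (C13, S; O > C12 > C14 > H) is assumed to be bought as enantiopure (S)-2-propyloxirane, which is otherwise accessible by hydrolytic kinetic resolution of the racemate with the appropriate (salen)Co catalyst enantiomer; the CIP order is the same in the epoxide and in the target.

Step 1
Reactants: 1 1,3,5-tris(benzyloxy)benzene; 2 6-bromohexanoic acid
Product: 4 6-bromo-1-[2,4,6-tris(benzyloxy)phenyl]hexan-1-one, via mixed trifluoroacetic anhydride 3 (not isolated)
Conditions: 2, TFAA, CH2Cl2, 0 °C; then 1, 0 °C → rt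
Reagents that add atoms: none
Why: Friedel–Crafts acylation through the mixed carboxylic–trifluoroacetic anhydride, in which the C3-symmetric, strongly activated triether offers three equivalent ring CH positions, the alkanoyl (not the trifluoroacetyl) group is transferred, the ketone formed deactivates the ring against a second acylation, and the metal-free acid medium should spare the benzyl ethers and the primary bromide.

Step 2
Reactants: 5 5-bromopent-1-ene; 6 (S)-2-propyloxirane
Product: 8 (S)-dec-9-en-4-ol, via pent-4-enylmagnesium bromide 7 (not isolated)
Conditions: 5, Mg, THF, rt; then CuI (10 mol%), 6, THF, −40 → 0 °C; H2O (sat. NH4Cl) work-up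
Reagents that add atoms: none
Why: Copper-catalysed Grignard opening of a terminal epoxide, an SN2 attack at the unsubstituted CH2 that does not touch the C–O bond of the stereocentre, so the (S) configuration bought with 6 is carried unchanged into what becomes C13 (no stereocentre is created anywhere in the route).

Step 3
Reactants: 8 (S)-dec-9-en-4-ol; 4 6-bromo-1-[2,4,6-tris(benzyloxy)phenyl]hexan-1-one
Product: 10 (S)-13-hydroxy-1-[2,4,6-tris(benzyloxy)phenyl]hexadecan-1-one, via bis(9-BBN) adduct 9 (not isolated)
Conditions: 8 (1.3 equiv), 9-BBN (2.2 equiv B–H per 8), THF, 0 °C → rt; then K3PO4·H2O, 4, Pd(OAc)2 (4 mol%), PCy3 (8 mol%), THF, rt; aqueous work-up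
Reagents that add atoms: none
Why: Anti-Markovnikov hydroboration with 9-BBN puts boron on the terminal alkene carbon (the future C7) and so reverses its polarity to a nucleophile, while the free hydroxyl is masked in the same pot as its B-alkoxy-9-BBN borinate with loss of H2. Pd(0)/PCy3 then adds oxidatively (SN2-type) to the primary C6–Br bond of 4, the hydroxide-activated borate transfers only its primary alkyl group (the secondary B–C bonds of the bicyclic cage stay), and reductive elimination forms the C6–C7 bond. The closest known reaction type is the room-temperature B-alkyl Suzuki–Miyaura alkyl–alkyl coupling of primary alkyl bromides that carry β-hydrogens. No ring is closed and no stereocentre is formed; C13 is remote from the reacting centres and keeps its (S) configuration, and the borinate is hydrolysed back to the free carbinol on work-up. The step needs chemoselectivity for coupling over β-hydride elimination (secured by the bulky, electron-rich PCy3), over cyclisation of 4 through its C2 enolate (mild K3PO4·H2O at rt) and over attack on the C1 carbonyl (shielded by the two ortho benzyloxy groups; residual B–H is destroyed by the hydrate water before 4 is added).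

Step 4
Reactants: 10 (S)-13-hydroxy-1-[2,4,6-tris(benzyloxy)phenyl]hexadecan-1-one
Product: 11 (S)-13-hydroxy-1-(2,4,6-trihydroxyphenyl)hexadecan-1-one
Conditions: H2 (1 atm), 10% Pd/C, EtOAc–MeOH, rt
Reagents that add atoms: none
Why: Heterogeneous catalytic hydrogenolysis of the three aryl benzyl ethers, which should spare the non-benzylic C13 carbinol and the C1 carbonyl, the latter being a vinylogous acid locked by hydrogen bonds to the two ortho hydroxyls once these are freed.

**Compound list**

1 | 1,3,5-tris(benzyloxy)benzene (phloroglucinol tribenzyl ether) | c1ccc(COc2cc(OCc3ccccc3)cc(OCc3ccccc3)c2)cc1 | starting material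
2 | 6-bromohexanoic acid | OC(=O)CCCCCBr | starting material
3 | 6-bromohexanoic trifluoroacetic anhydride (mixed anhydride) | O=C(CCCCCBr)OC(=O)C(F)(F)F | intermediate
4 | 6-bromo-1-[2,4,6-tris(benzyloxy)phenyl]hexan-1-one | BrCCCCCC(=O)c1c(OCc2ccccc2)cc(OCc2ccccc2)cc1OCc1ccccc1 | intermediate
5 | 5-bromopent-1-ene | C=CCCCBr | starting material
6 | (S)-2-propyloxirane [(S)-1,2-epoxypentane] | CCC[C@H]1CO1 | starting material
7 | pent-4-enylmagnesium bromide | C=CCCC[Mg]Br | intermediate
8 | (S)-dec-9-en-4-ol | CCC[C@H](O)CCCCC=C | intermediate
9 | 9-[(S)-7-(9-borabicyclo[3.3.1]nonan-9-yloxy)decyl]-9-borabicyclo[3.3.1]nonane (C-boryl, O-boryl bis-9-BBN adduct of 8) | CCC[C@H](OB1C2CCCC1CCC2)CCCCCCB1C2CCCC1CCC2 | intermediate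
10 | (S)-13-hydroxy-1-[2,4,6-tris(benzyloxy)phenyl]hexadecan-1-one | CCC[C@H](O)CCCCCCCCCCCC(=O)c1c(OCc2ccccc2)cc(OCc2ccccc2)cc1OCc1ccccc1 | intermediate
11 | (S)-13-hydroxy-1-(2,4,6-trihydroxyphenyl)hexadecan-1-one | CCC[C@H](O)CCCCCCCCCCCC(=O)c1c(O)cc(O)cc1O | target

**Step count.** Total steps: 4. Longest linear sequence: 3 steps (step 2 → step 3 → step 4; step 1 → step 3 → step 4 is equally long).

**Steps most likely to fail**

Step 3 (key step). The coupling may be eroded by β-hydride elimination from the alkylpalladium intermediate, by slow transmetalation of the borinate-bearing alkylborane, or by base-promoted intramolecular enolate alkylation of the bromoketone. Fallback: the C6–C7 bond would be made as an alkene by olefin cross-metathesis and saturated afterwards. Setting out from 1, the mixed-anhydride acylation of step 1 run with hept-6-enoic acid (C=CCCCCC(=O)O) in place of 2 should give 1-[2,4,6-tris(benzyloxy)phenyl]hept-6-en-1-one F1. Setting out from 6, the copper-catalysed opening of step 2 run with hex-5-enylmagnesium bromide (from 6-bromohex-1-ene) should give (S)-undec-10-en-4-ol F2. Cross-metathesis of F1 with an excess of F2 (Grubbs second-generation catalyst, CH2Cl2, 40 °C) should give (S)-13-hydroxy-1-[2,4,6-tris(benzyloxy)phenyl]hexadec-6-en-1-one F3 with loss of ethene, expected as an E/Z mixture. The conditions of step 4 would then saturate the C6=C7 bond and cleave the benzyl ethers in one operation, coming back to the route at 11.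

Step 1. Trifluoroacetylation of the very electron-rich ring may compete with transfer of the alkanoyl group, and the acid may induce benzyl migration or loss. Fallback: the acyl group would be installed before the benzyl ethers. Setting out from 2, Nencki-type acylation of unprotected phloroglucinol (Oc1cc(O)cc(O)c1) in BF3·OEt2 at 80 °C should give 6-bromo-1-(2,4,6-trihydroxyphenyl)hexan-1-one F4. Exhaustive O-benzylation (excess BnBr, K2CO3, DMF) would then come back to the route at 4.

Step 4. Over-reduction of the benzylic C1 carbonyl or stalling of the hydrogenolysis at partly benzylated stages may occur. Fallback: non-reductive Lewis-acid debenzylation, setting out from 10 with BCl3 and pentamethylbenzene as cation scavenger (CH2Cl2, −78 °C, then MeOH), coming back to the route at 11; no new compound is made (F0).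

**Further compounds**

F1 | step 3 | 1-[2,4,6-tris(benzyloxy)phenyl]hept-6-en-1-one | C=CCCCCC(=O)c1c(OCc2ccccc2)cc(OCc2ccccc2)cc1OCc1ccccc1
F2 | step 3 | (S)-undec-10-en-4-ol | CCC[C@H](O)CCCCCC=C
F3 | step 3 | (S,E)-13-hydroxy-1-[2,4,6-tris(benzyloxy)phenyl]hexadec-6-en-1-one (E isomer drawn, Z isomer also expected) | CCC[C@H](O)CCCCC/C=C/CCCCC(=O)c1c(OCc2ccccc2)cc(OCc2ccccc2)cc1OCc1ccccc1
F4 | step 1 | 6-bromo-1-(2,4,6-trihydroxyphenyl)hexan-1-one | BrCCCCCC(=O)c1c(O)cc(O)cc1O
F0 | step 4 | none | none
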